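## Retrosynthetic overview

1. The target comes from three late operations. Hydroxide opens a cis-β-lactone that masks C3-OH and C1-CO2H together, HN3 adds at C2 of the quinone, and a 5,8-dimethoxy-1-acyl-2-naphthol is oxidatively demethylated.
2. Key disconnection: the acyl-bearing carbon of ring B is excised. This leads back to 4,7-dimethoxy-2-methylindan-1-one and a side-chain diazomethyl ketone, joined by a five-to-six ring expansion (1,2-aryl shift) and then dehydrogenation. That one step builds ring B, frees the 6-OH and joins the two halves.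
3. The β-lactone comes from a trans-(S,S)-epoxide and CO (three-to-four ring expansion, inversion at C2). The epoxide comes from Shi epoxidation of a skipped dienone, itself made by asymmetric hydroformylation of (E)-piperylene and a stabilised-ylide Wittig reaction.
4. Ring order: ring A arrives with the arene, then the cyclopentanone ring is closed (Friedel–Crafts). In parallel, oxirane then oxetanone. The cyclopentanone is expanded to ring B, ring A is oxidised to the quinone, and the oxetanone is opened last.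

Locants: side chain C1–C7 follow the heptenoic acid of the target. Ring locants follow 1,4-naphthoquinone (NH2 at C2, acyl at C5, OH at C6, CH3 at C7).

Assumption: the (R,R,R) antipode of the bis(diazaphospholane) ligand BisDiazaphos is taken to give (S)-8; if the correlation is opposite, the mirror-image ligand is used and nothing else changes.

## Route

Step 1
Reactants: 1 1,4-dimethoxybenzene; 2 methacrylic acid
Product: 3 (±)-4,7-dimethoxy-2-methylindan-1-one
Conditions: PPA, 65 °C, 3 h
Reagents that add atoms: none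
Why: Friedel–Crafts acylation followed by intramolecular Friedel–Crafts alkylation of the aryl isopropenyl ketone ortho to the second methoxy group; the symmetry of 1 allows one regioisomer only, and the racemic centre is erased in step 7.

Step 2
Reactants: 4 3-bromobutan-2-one
Product: 6 ylide 3-(triphenyl-λ5-phosphanylidene)butan-2-one, via phosphonium bromide 5 (not isolated)
Conditions: PPh3, PhMe, reflux; then 2 M NaOH, CH2Cl2, rt
Reagents that add atoms: triphenylphosphine, c1ccc(cc1)P(c1ccccc1)c1ccccc1
Why: SN2 quaternisation of PPh3 and deprotonation of the acidic α-CH give the acyl-stabilised Wittig ylide.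

Step 3
Reactants: 7 (E)-penta-1,3-diene; 6 ylide 3-(triphenyl-λ5-phosphanylidene)butan-2-one
Product: 9 (3E,5S,6E)-3,5-dimethylocta-3,6-dien-2-one, via aldehyde 8 (not isolated)
Conditions: Rh(acac)(CO)2 (0.5 mol %), (R,R,R)-BisDiazaphos (0.6 mol %), CO/H2 (1:1, 10 bar), THF, 40 °C; vent; then 6 (1.2 equiv), PhCO2H (10 mol %), 40 °C
Reagents that add atoms: carbon monoxide, [C-]#[O+]
Why: Rhodium-catalysed asymmetric hydroformylation of an E-1,3-diene adds H to the terminal CH2 and CHO to the adjacent carbon under ligand control, which sets C4 (S in 8 and 9, R in the target by CIP change) and keeps the E-propenyl group; the epimerisable aldehyde is trapped at once by a stabilised-ylide Wittig olefination, which gives the E enone.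

Step 4
Reactants: 9 (3E,5S,6E)-3,5-dimethylocta-3,6-dien-2-one
Product: 10 (3E,5R)-3-methyl-5-[(2S,3S)-3-methyloxiran-2-yl]hex-3-en-2-one
Conditions: 1,2:4,5-di-O-isopropylidene-β-L-erythro-2,3-hexodiulo-2,6-pyranose (ent-Shi ketone, 30 mol %), 2KHSO5·KHSO4·K2SO4, K2CO3, Bu4NHSO4, MeCN–CH2(OMe)2/aq Na2B4O7 buffer (pH 10.5), 0 °C
Reagents that add atoms: potassium peroxymonosulfate, [K+].[O-]S(=O)(=O)OO
Why: Shi asymmetric epoxidation, in which the L-series chiral dioxirane delivers oxygen to the electron-rich E-disubstituted alkene under reagent control to give the (S,S)-oxirane (sets C3 and the C2 centre to be inverted); the electron-poor enone is untouched, and any minor C4 antipode from step 3 becomes a separable diastereomer.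

Step 5
Reactants: 10 (3E,5R)-3-methyl-5-[(2S,3S)-3-methyloxiran-2-yl]hex-3-en-2-one
Product: 11 (3R,4S)-3-methyl-4-[(2R,3E)-4-methyl-5-oxohex-3-en-2-yl]oxetan-2-one
Conditions: [(salph)Al(THF)2][Co(CO)4] (5 mol %; salph = N,N′-bis(3,5-di-tert-butylsalicylidene)-1,2-phenylenediamine dianion), CO (60 bar), DME, 50 °C
Reagents that add atoms: carbon monoxide, [C-]#[O+]
Why: Ring-expanding epoxide carbonylation, in which the aluminium cation activates the oxirane, Co(CO)4− opens it by SN2 at the less hindered methyl-bearing carbon with inversion, CO inserts with retention and the alkoxide closes on the acyl cobalt; the trans-(S,S)-epoxide therefore gives the cis-(3R,4S)-lactone (C2 becomes R, C3 stays S).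

Step 6
Reactants: 11 (3R,4S)-3-methyl-4-[(2R,3E)-4-methyl-5-oxohex-3-en-2-yl]oxetan-2-one
Product: 13 (3R,4S)-4-[(2R,3E)-6-diazo-4-methyl-5-oxohex-3-en-2-yl]-3-methyloxetan-2-one, via trifluoroacetyl diketone 12 (not isolated)
Conditions: LiN(SiMe3)2 (1.05 equiv), THF, −78 °C; CF3CO2CH2CF3; 5 % HCl wash; then MsN3, Et3N, H2O (1 equiv), MeCN, rt
Reagents that add atoms: methanesulfonyl azide, CS(=O)(=O)N=[N+]=[N-]; 2,2,2-trifluoroethyl trifluoroacetate (CF3CO group of 12 only), O=C(OCC(F)(F)F)C(F)(F)F
Why: Danheiser detrifluoroacetylative diazo transfer, in which kinetic α′-deprotonation of the methyl enone (more acidic than the lactone α-CH, faster than γ-deprotonation), trifluoroacetylation and Regitz-type transfer with loss of the CF3CO group give the α′-diazo enone without touching the three stereocentres.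

Step 7
Reactants: 13 (3R,4S)-4-[(2R,3E)-6-diazo-4-methyl-5-oxohex-3-en-2-yl]-3-methyloxetan-2-one; 3 (±)-4,7-dimethoxy-2-methylindan-1-one
Product: 15 (3R,4S)-4-[(2R,3E)-5-(2-hydroxy-5,8-dimethoxy-3-methylnaphthalen-1-yl)-4-methyl-5-oxopent-3-en-2-yl]-3-methyloxetan-2-one, via acyltetralone 14 (not isolated)
Conditions: 3 (1.5 equiv), Sc(OTf)3 (20 mol %), 4 Å MS, CH2Cl2, −20 °C to rt, slow addition of 13; then DDQ (1.1 equiv), rt
Reagents that add atoms: none
Why: Proposed new method: Sc(OTf)3 sits in a six-membered chelate between C1=O and the 7-OMe of 3, the diazo carbon of 13 adds to this activated carbonyl, and the β-oxido diazonium loses N2 with an antiperiplanar 1,2-shift of the ortho-methoxy-activated aryl carbon C7a (aryl over secondary alkyl, phenonium-like transition state), so the cyclopentanone grows to the 1-acyl-2-tetralone 14 whose inserted carbon already carries the whole side chain, and DDQ then abstracts the electron-rich benzylic hydride of its enol to give the hydrogen-bonded 1-acyl-2-naphthol 15 (the stereorandom ring centres of 14 vanish and the side-chain centres are untouched); the closest known reactions are the Lewis-acid-promoted Tiffeneau–Demjanov/Büchner–Curtius–Schlotterbeck homologations of cycloalkanones with ethyl diazoacetate and of aryl ketones with Me3SiCHN2 (aryl migration), but insertion of an acyldiazomethane into a 1-indanone has not been shown.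

Step 8
Reactants: 15 (3R,4S)-4-[(2R,3E)-5-(2-hydroxy-5,8-dimethoxy-3-methylnaphthalen-1-yl)-4-methyl-5-oxopent-3-en-2-yl]-3-methyloxetan-2-one
Product: 16 (3R,4S)-4-[(2R,3E)-5-(2-hydroxy-3-methyl-5,8-dioxo-5,8-dihydronaphthalen-1-yl)-4-methyl-5-oxopent-3-en-2-yl]-3-methyloxetan-2-one
Conditions: (NH4)2Ce(NO3)6 (2.5 equiv), MeCN–H2O (2:1), 0 °C, 20 min
Reagents that add atoms: water, O
Why: Oxidative demethylation of a 1,4-dimethoxyarene, in which water attacks the arene radical cation at both ipso carbons and both methoxy groups leave as methanol; the chelated acyl-naphthol ring B is harder to oxidise, and lactone and enone tolerate the cold acidic medium.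

Step 9
Reactants: 16 (3R,4S)-4-[(2R,3E)-5-(2-hydroxy-3-methyl-5,8-dioxo-5,8-dihydronaphthalen-1-yl)-4-methyl-5-oxopent-3-en-2-yl]-3-methyloxetan-2-one
Product: 18 (2R,3S,4R,5E)-7-(6-amino-2-hydroxy-3-methyl-5,8-dioxo-5,8-dihydronaphthalen-1-yl)-3-hydroxy-2,4,6-trimethyl-7-oxohept-5-enoic acid, via aminoquinone lactone 17 (not isolated)
Conditions: NaN3 (3 equiv), AcOH, THF–H2O, rt; then LiOH, 0 °C; 1 M HCl to pH 3
Reagents that add atoms: sodium azide, [Na+].[N-]=[N+]=[N-]; lithium hydroxide, [Li+].[OH-]
Why: Conjugate addition of hydrazoic acid to the quinone, where the 6-OH is para-conjugated with C1=O and deactivates it, so the C4=O enone (next to the electron-withdrawing C5 acyl group) directs attack to C2 and the azidohydroquinone collapses by internal redox loss of N2 to the 2-aminoquinone; cold hydroxide then cleaves the β-lactone at the acyl–oxygen bond, which retains C2 and C3.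

## Compound list

1 | 1,4-dimethoxybenzene (hydroquinone carried as its bis(methyl ether); both O-methyl groups are protecting groups that leave in step 8) | COc1ccc(OC)cc1 | starting material
2 | methacrylic acid | CC(=C)C(=O)O | starting material
3 | (±)-4,7-dimethoxy-2-methylindan-1-one | COc1ccc(OC)c2c1CC(C)C2=O | intermediate
4 | 3-bromobutan-2-one (racemic) | CC(=O)C(C)Br | starting material
5 | (3-oxobutan-2-yl)triphenylphosphonium bromide | CC(=O)C(C)[P+](c1ccccc1)(c1ccccc1)c1ccccc1.[Br-] | intermediate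
6 | 3-(triphenyl-λ5-phosphanylidene)butan-2-one | CC(=O)C(C)=P(c1ccccc1)(c1ccccc1)c1ccccc1 | intermediate
7 | (E)-penta-1,3-diene | C=C/C=C/C | starting material
8 | (2S,3E)-2-methylpent-3-enal | O=C[C@@H](C)/C=C/C | intermediate
9 | (3E,5S,6E)-3,5-dimethylocta-3,6-dien-2-one | C/C(=C\[C@@H](C)/C=C/C)C(C)=O | intermediate
10 | (3E,5R)-3-methyl-5-[(2S,3S)-3-methyloxiran-2-yl]hex-3-en-2-one | C/C(=C\[C@@H](C)[C@@H]1O[C@H]1C)C(C)=O | intermediate
11 | (3R,4S)-3-methyl-4-[(2R,3E)-4-methyl-5-oxohex-3-en-2-yl]oxetan-2-one | C/C(=C\[C@@H](C)[C@@H]1OC(=O)[C@@H]1C)C(C)=O | intermediate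
12 | (3R,4S)-3-methyl-4-[(2R,3E)-8,8,8-trifluoro-4-methyl-5,7-dioxooct-3-en-2-yl]oxetan-2-one | C/C(=C\[C@@H](C)[C@@H]1OC(=O)[C@@H]1C)C(=O)CC(=O)C(F)(F)F | intermediate
13 | (3R,4S)-4-[(2R,3E)-6-diazo-4-methyl-5-oxohex-3-en-2-yl]-3-methyloxetan-2-one | C/C(=C\[C@@H](C)[C@@H]1OC(=O)[C@@H]1C)C(=O)C=[N+]=[N-] | intermediate
14 | (3R,4S)-4-[(2R,3E)-5-(5,8-dimethoxy-3-methyl-2-oxo-1,2,3,4-tetrahydronaphthalen-1-yl)-4-methyl-5-oxopent-3-en-2-yl]-3-methyloxetan-2-one (epimer mixture at ring C1 and C3, largely enolised) | C/C(=C\[C@@H](C)[C@@H]1OC(=O)[C@@H]1C)C(=O)C2C(=O)C(C)Cc3c(OC)ccc(OC)c32 | intermediate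
15 | (3R,4S)-4-[(2R,3E)-5-(2-hydroxy-5,8-dimethoxy-3-methylnaphthalen-1-yl)-4-methyl-5-oxopent-3-en-2-yl]-3-methyloxetan-2-one | C/C(=C\[C@@H](C)[C@@H]1OC(=O)[C@@H]1C)C(=O)c2c(O)c(C)cc3c(OC)ccc(OC)c23 | intermediate
16 | (3R,4S)-4-[(2R,3E)-5-(2-hydroxy-3-methyl-5,8-dioxo-5,8-dihydronaphthalen-1-yl)-4-methyl-5-oxopent-3-en-2-yl]-3-methyloxetan-2-one | C/C(=C\[C@@H](C)[C@@H]1OC(=O)[C@@H]1C)C(=O)c2c(O)c(C)cc3c2C(=O)C=CC3=O | intermediate
17 | (3R,4S)-4-[(2R,3E)-5-(6-amino-2-hydroxy-3-methyl-5,8-dioxo-5,8-dihydronaphthalen-1-yl)-4-methyl-5-oxopent-3-en-2-yl]-3-methyloxetan-2-one | C/C(=C\[C@@H](C)[C@@H]1OC(=O)[C@@H]1C)C(=O)c2c(O)c(C)cc3c2C(=O)C=C(N)C3=O | intermediate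
18 | (2R,3S,4R,5E)-7-(6-amino-2-hydroxy-3-methyl-5,8-dioxo-5,8-dihydronaphthalen-1-yl)-3-hydroxy-2,4,6-trimethyl-7-oxohept-5-enoic acid (CNP0236465.1) | C/C(=C\[C@@H](C)[C@H](O)[C@@H](C)C(=O)O)C(=O)c1c(O)c(C)cc2c1C(=O)C=C(N)C2=O | target

## Step count and risks

Total step count: 9.
Longest linear sequence: 8 (4 → 6 → 9 → 10 → 11 → 13 → 15 → 16 → 18). The arene branch (1 + 2 → 3) joins at step 7.

**Step 7 (the proposed new step).**
- The methoxy-deactivated carbonyl of 3 may not capture the weakly nucleophilic acyldiazomethane before the Lewis acid destroys 13.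
- The secondary alkyl carbon may migrate in part instead of the aryl carbon.
- The fallback uses known chemistry only. It sets out from 13 and 3 and comes back at 14.
- LiN(iPr)2 is added at −78 °C to a THF solution of both partners and the mixture is quenched cold with AcOH. This is the aldol-type addition of a lithiated α-diazo ketone to a ketone, and it no longer depends on Lewis-acid activation. It gives the isolated tertiary α-diazo-β-hydroxy ketone F1.
- Rh2(OAc)4 (1 mol %) in CH2Cl2 at rt turns F1 into the rhodium carbenoid, which undergoes the known 1,2-shift ring expansion of cyclic α-diazo-β-hydroxy carbonyl compounds (aryl over alkyl) to give 14.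
- DDQ then gives 15 as in step 7.

**Step 5.**
- A trans-disubstituted, α-branched epoxide carbonylates slowly.
- It may isomerise to the ketone.
- The enone may tie up the aluminium cation.
- The fallback drops the epoxide altogether. It sets out from 7 and comes back at 11.
- Hydroformylation of 7 with the mirror-image ligand gives (2R,3E)-2-methylpent-3-enal F2.
- The cinchona-alkaloid-catalysed acyl halide–aldehyde cyclocondensation follows: propionyl chloride, iPr2NEt, O-trimethylsilylquinidine or its pseudoenantiomer O-trimethylsilylquinine (whichever gives the 3R,4S sense), LiI, CH2Cl2–Et2O, −78 °C.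
- This gives the cis-lactone (3R,4S)-3-methyl-4-[(2R,3E)-pent-3-en-2-yl]oxetan-2-one F3.
- Ozonolysis (O3, CH2Cl2, −78 °C; Me2S) cuts the propenyl group to the lactone aldehyde (2S)-2-[(2S,3R)-3-methyl-4-oxooxetan-2-yl]propanal F4.
- Wittig olefination of F4 with 6 gives 11.

**Step 3.**
- The enantioselectivity on piperylene itself is unproven.
- Aldehyde 8 can racemise or slip into conjugation during the slow Wittig reaction.
- The fallback replaces catalysis by auxiliary control. It sets out from ylide 6, with diene 7 replaced by commercial (E)-pent-3-enoic acid, and comes back at 8 and hence 9.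
- The acid is coupled (pivaloyl chloride, Et3N, LiCl) with (S)-4-benzyloxazolidin-2-one to give the imide (4S)-4-benzyl-3-[(3E)-pent-3-enoyl]-1,3-oxazolidin-2-one F5.
- Evans α-methylation (NaN(SiMe3)2, MeI, −78 °C) gives (4S)-4-benzyl-3-[(2S,3E)-2-methylpent-3-enoyl]-1,3-oxazolidin-2-one F6.
- LiBH4 releases (2S,3E)-2-methylpent-3-en-1-ol F7.
- Dess–Martin oxidation of F7 gives 8, which is treated in the same flask with 6 to give 9.

## Further compounds

F1 | step 7 | (3R,4S)-4-[(2R,3E)-6-diazo-6-(1-hydroxy-4,7-dimethoxy-2-methyl-2,3-dihydro-1H-inden-1-yl)-4-methyl-5-oxohex-3-en-2-yl]-3-methyloxetan-2-one | C/C(=C\[C@@H](C)[C@@H]1OC(=O)[C@@H]1C)C(=O)C(=[N+]=[N-])C2(O)C(C)Cc3c(OC)ccc(OC)c32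
F2 | step 5 | (2R,3E)-2-methylpent-3-enal | C/C=C/[C@@H](C)C=O
F3 | step 5 | (3R,4S)-3-methyl-4-[(2R,3E)-pent-3-en-2-yl]oxetan-2-one | C/C=C/[C@@H](C)[C@@H]1OC(=O)[C@@H]1C
F4 | step 5 | (2S)-2-[(2S,3R)-3-methyl-4-oxooxetan-2-yl]propanal | O=C[C@@H](C)[C@@H]1OC(=O)[C@@H]1C
F5 | step 3 | (4S)-4-benzyl-3-[(3E)-pent-3-enoyl]-1,3-oxazolidin-2-one | C/C=C/CC(=O)N1[C@@H](Cc2ccccc2)COC1=O
F6 | step 3 | (4S)-4-benzyl-3-[(2S,3E)-2-methylpent-3-enoyl]-1,3-oxazolidin-2-one | C/C=C/[C@H](C)C(=O)N1[C@@H](Cc2ccccc2)COC1=O
F7 | step 3 | (2S,3E)-2-methylpent-3-en-1-ol | C/C=C/[C@H](C)CO
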